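The runs are simulated on assumed constants; the scatter is artificial.

Write the balance of the free catalyst, charged in the smallest amount at 56 µM: what is working plus what is held elsewhere. The capture agent stands at 1.40 mM, 25.0 times that charge, so if it takes one catalyst each, it can hold the whole charge.

in all of them: gas 15 mM (held); free catalyst 56 µM; temperature 100 °C

| flask | starting material | second substrate | capture agent | remark | time |
|---|---|---|---|---|---|
| Saturday's | 0.028 M | 0.028 M | 1.4 mM | the very flask that is asked about, followed so far |  |
| Sunday's | 0.014 M | 0.028 M | 1.4 mM | run made earlier |  |
| flask | 0.028 M | 0.0280 M | 1.40 mM |  | 4.0 d |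

- Saturday's (time / h: target / %, starting material / %): 5.00: 16, 84; 8.00: 26, 79; 12.0: 35, 71; 20.0: 41, 59; 40.0: 42, 58; 60.0: 42, 56
- Sunday's (time / h: target / %, starting material / %): 0.667: 2, 99; 2.00: 6, 91; 4.00: 14, 84; 5.00: 21, 76; 8.00: 34, 68; 10.0: 42, 63

(each reading ± 2 percentage points)

- what is taken out of target is counted as made
- the numbers in the tables scatter with a standard deviation of 2 percentage points
- at the start none of the gas is in solution
- additions bring no volume worth counting
- the earlier runs do not show what temperature does; that part of a forecast is a guess

- ash: at 4.0 d add free catalyst, 100 % of the amount charged, then wait 30 h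
- cedar: at 4.0 d take out 90 % of the target then present, then wait 30 h
- maple: change nothing and wait 30 h more
- alder: at 4.0 d raise the temperature by 25 K, then wait 30 h

- target, in percent of the starting material first charged, at 4.0 d
- the remedy with the largest gain of target, or "none" below 2 percentage points (ash / cedar / maple / alder / none)
- target present, with what was taken out counted in, in percent of the starting material first charged, after cedar
- target present, with what was taken out counted in, in percent of the starting material first charged, after maple

Saturday's run is this flask so far. Its target climbs to 41 % at 20.0 h and reads 42 % at 60.0 h, with 56 % of the starting material still there. Sunday's run, with the same catalyst charge, reads 42 % of a smaller charge of starting material at 10.0 h and is still climbing, but at 5.88 mM it stands below Saturday's last reading of 11.8 mM, so its readings show no stop to set beside Saturday's. These runs do not exclude an equilibrium; your reckoning here is a choice. Suppose each catalyst risks capture at a fixed small chance per turn, with gas and capture agent held as charged. Then the target made per catalyst charged, the catalyst budget or turnover number, is a constant, and Saturday's plateau reads it as 210, within the scatter.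

Now turn the settings by hand. Waiting (maple) adds no target once the catalyst is captured, so the flask stays near 42 %. Taking target out (cedar) changes nothing either, since the budget counts target made, not target present. Adding 100 % of the catalyst (ash) opens a new budget worth 42 percentage points, and the 56 % of starting material can supply that. Raising the temperature by 25 K (alder) is a guess, but captured catalyst should give no gain.

The forecast says “So the flask sits at equilibrium” and gives 42 %, cedar as best, 59 % after cedar and 42 % after maple.

The flask gives 43.7 %, 43.7 % after cedar and 43.7 % after maple; ash is best, gaining 40 points.

    starting material + free catalyst ⇌ catalyst intermediate A (K = 52.0 M⁻¹, k = 3000 M⁻¹ h⁻¹, Ea = 58.0 kJ mol⁻¹, ΔH = 15.0 kJ mol⁻¹)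
    second substrate + free catalyst ⇌ catalyst intermediate B (K = 96.0 M⁻¹, k = 52000 M⁻¹ h⁻¹, Ea = 60.0 kJ mol⁻¹, ΔH = −53.0 kJ mol⁻¹)
    catalyst intermediate A + capture agent → trapped intermediate (k = 780 M⁻¹ h⁻¹, Ea = 52.0 kJ mol⁻¹)
    gas ⇌ coupling partner, rate k4*(csat - [coupling partner]) (kL = 11.0 h⁻¹)
    coupling partner + catalyst intermediate A → free catalyst + target (k = 16000 M⁻¹ h⁻¹, Ea = 63.0 kJ mol⁻¹)
    coupling partner + catalyst intermediate B → free catalyst + second product (k = 8800 M⁻¹ h⁻¹, Ea = 45.0 kJ mol⁻¹)
    (constants at 100 °C)

In the flask at 9.60 h, catalyst intermediate A goes on to target 224 times for each capture. In the flask at 48.0 h the trapped intermediate holds 99.7 % of the catalyst. The budget puts a neighbour charged with 1.4 × 10⁻⁵ M of free catalyst at 10.5 %, and that neighbour holds 10.9 % at 96.0 h.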